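**Plan**
- Retrosynthesis: the MOM and TBS groups come off last, the prenyl C=C is cut back to an 8‑allyl group (cross‑metathesis), C4=O is traced to a C4–OMe ether and C3–OH to a C3–Si bond.
- The pyranone ring O1–C2–C3–C4–C4a–C8a is a formal [4+2] adduct. Cutting O1–C2 and C3–C4 gives an A‑ring heterodiene O1=C8a–C4a=C4 (a fully substituted salicylaldehyde, used as its O‑methyl oxocarbenium) and a C2=C3 (E)‑β‑silylstyrene carrying the B ring.
- Forward: the A‑ring aldehyde (five steps from 2‑methoxyresorcinol) and the B‑ring vinylsilane (three steps from 2,5‑dihydroxybenzaldehyde) are made separately. The pyran ring, the only ring formed, arises in the annulation. Then C3–Si → C3–OH, C4–OMe → C4=O, allyl → prenyl and deprotection.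
- Stereochemistry: 2,3‑trans from the E alkene by suprafacial addition; absolute sense from a chiral phosphoric acid ion pair; C3–O by Tamao–Fleming oxidation with retention; C4 is a disposable centre.
- The silicon group is benzyldimethylsilyl, so the C–Si oxidation needs only fluoride and peroxide and never acid, which would expel the β‑methoxy group.

Key step: step 9

Assumption: which enantiomer of the chiral phosphoric acid leads to the (2R,3S,4R) adduct cannot be predicted with confidence; whichever one delivers that adduct is used.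

**Step 1**
Reactants: 1 2‑methoxyresorcinol
Product: 2 2‑methoxy‑1,3‑bis(methoxymethoxy)benzene
Conditions: MOMCl, i‑Pr2NEt, CH2Cl2, 0 °C → rt
Reagents that add atoms: chloromethyl methyl ether, COCCl
Why: MOM protection (Williamson‑type O‑alkylation of both phenols) gives acetal ethers that tolerate the base, heat and metal catalysis ahead and leave in one acid step at the end.

**Step 2**
Reactants: 2 2‑methoxy‑1,3‑bis(methoxymethoxy)benzene
Product: 4 4‑methoxy‑3,5‑bis(methoxymethoxy)phenol, via arylboronic pinacol ester 3 (not isolated)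
Conditions: [Ir(OMe)(cod)]2 (cat.), dtbpy (cat.), B2pin2, THF, 80 °C; then aq. NaOH, 30% H2O2, 0 °C → rt
Reagents that add atoms: bis(pinacolato)diboron, CC1(C)OB(OC1(C)C)B1OC(C)(C)C(C)(C)O1 (boron of 3); hydrogen peroxide, OO (oxygen of 4)
Why: iridium‑catalysed C–H borylation is sterically controlled and should select the only C–H with no ortho substituent (para to OMe), and basic peroxide oxidation of the C–B bond then gives the phenol in the same flask.

**Step 3**
Reactants: 4 4‑methoxy‑3,5‑bis(methoxymethoxy)phenol; 5 allyl bromide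
Product: 6 5‑(allyloxy)‑2‑methoxy‑1,3‑bis(methoxymethoxy)benzene
Conditions: K2CO3, acetone, reflux
Reagents that add atoms: none
Why: Williamson ether synthesis; the phenoxide is alkylated on oxygen by the allylic bromide under mild carbonate conditions.

**Step 4**
Reactants: 6 5‑(allyloxy)‑2‑methoxy‑1,3‑bis(methoxymethoxy)benzene
Product: 7 2‑allyl‑4‑methoxy‑3,5‑bis(methoxymethoxy)phenol
Conditions: PhNEt2, 190 °C
Reagents that add atoms: none
Why: aromatic Claisen rearrangement; the two ortho positions are equivalent and the para position is blocked by OMe, so a single C‑allyl phenol should result after rearomatisation.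

**Step 5**
Reactants: 7 2‑allyl‑4‑methoxy‑3,5‑bis(methoxymethoxy)phenol
Product: 8 3‑allyl‑2‑hydroxy‑5‑methoxy‑4,6‑bis(methoxymethoxy)benzaldehyde
Conditions: MgCl2, Et3N, (CH2O)n, MeCN, reflux
Reagents that add atoms: paraformaldehyde (formaldehyde unit), C=O
Why: magnesium‑mediated ortho‑formylation (Casnati–Skattebøl); the magnesium phenoxide delivers formaldehyde to the only free ring position and hydride transfer to a second formaldehyde gives the aldehyde without acid that would cleave MOM ethers.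

**Step 6**
Reactants: 9 2,5‑dihydroxybenzaldehyde
Product: 10 2,5‑bis(methoxymethoxy)benzaldehyde
Conditions: MOMCl, i‑Pr2NEt, CH2Cl2, reflux
Reagents that add atoms: chloromethyl methyl ether, COCCl
Why: MOM protection of both phenols masks the oxidation‑prone hydroquinone until the last step.

**Step 7**
Reactants: 10 2,5‑bis(methoxymethoxy)benzaldehyde
Product: 11 2‑ethynyl‑1,4‑bis(methoxymethoxy)benzene
Conditions: Ohira–Bestmann reagent, K2CO3, MeOH, rt
Reagents that add atoms: dimethyl (1‑diazo‑2‑oxopropyl)phosphonate, COP(=O)(OC)C(=[N+]=[N-])C(C)=O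
Why: Seyferth–Gilbert homologation (Ohira–Bestmann variant) converts the non‑enolisable aryl aldehyde into the terminal alkyne under carbonate/methanol conditions that MOM ethers tolerate.

**Step 8**
Reactants: 11 2‑ethynyl‑1,4‑bis(methoxymethoxy)benzene; 12 benzyldimethylsilane
Product: 13 (E)‑benzyl{2‑[2,5‑bis(methoxymethoxy)phenyl]ethenyl}dimethylsilane
Conditions: PtCl2 (cat.), XPhos (cat.), THF, 60 °C
Reagents that add atoms: none
Why: platinum‑catalysed syn hydrosilylation of a terminal arylalkyne with a bulky phosphine should place silicon on the terminal carbon and give the (E)‑β‑vinylsilane; the benzyldimethylsilyl group is acid‑stable yet fluoride‑activatable for the later oxidation.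

**Step 9**
Reactants: 8 3‑allyl‑2‑hydroxy‑5‑methoxy‑4,6‑bis(methoxymethoxy)benzaldehyde; 13 (E)‑benzyl{2‑[2,5‑bis(methoxymethoxy)phenyl]ethenyl}dimethylsilane
Product: 16 (2R,3S,4R)‑8‑allyl‑3‑(benzyldimethylsilyl)‑2‑[2,5‑bis(methoxymethoxy)phenyl]‑4,6‑dimethoxy‑5,7‑bis(methoxymethoxy)chromane, via dimethyl acetal 14 (not isolated), via O‑methyl oxocarbenium ion 15 (not isolated)
Conditions: TRIP (10 mol %, enantiomer chosen for the configuration of 16), HC(OMe)3, 5 Å MS, PhMe, −20 °C → rt; Et3N quench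
Reagents that add atoms: trimethyl orthoformate, COC(OC)OC
Why: Proposed new method: the acid and the orthoformate turn 8 into acetal 14 and ionise it to the oxocarbenium (O‑methylated o‑quinone methide) 15, whose C4 attacks the silicon‑bearing alkene carbon of 13 while the phenol oxygen captures the developing C2 cation in an asynchronous, suprafacial inverse‑demand hetero‑[4+2]. The closest known reaction type is the acid‑promoted annulation of salicylaldehydes, orthoformates and styrenes to 4‑alkoxy‑2‑arylchromans, together with chiral phosphoric acid catalysed [4+2] reactions of o‑quinone methides; the β‑silylstyrene and enantiocontrol at an alkoxy‑substituted methide are the untested parts. The pyran ring closes in the hetero‑Diels–Alder mode, C3–C4 first and then the six‑membered O1–C2 closure of the phenol onto the benzylic, β‑silicon‑stabilised cation. C2/C3 trans follows from the E alkene, the 2,4‑cis placement of C4–OMe from the endo‑type orientation of the aryl group towards the (E)‑oxocarbenium, and the absolute sense from the chiral phosphate, which pairs with the cation and hydrogen‑bonds the phenol so that one face is shielded. The step needs C4‑to‑C(Si) regiochemistry, secured by the combined aryl and β‑silicon stabilisation at C2, and ring closure faster than loss of silicon, favoured by the intramolecular phenol, the weak acid, sieves that remove methanol and low temperature; the monosubstituted allyl group is too poor a nucleophile to compete. The C4 epimer is removed by chromatography here, because an exo adduct formed on the same cation face would carry the opposite C2/C3 configuration.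

**Step 10**
Reactants: 16 (2R,3S,4R)‑8‑allyl‑3‑(benzyldimethylsilyl)‑2‑[2,5‑bis(methoxymethoxy)phenyl]‑4,6‑dimethoxy‑5,7‑bis(methoxymethoxy)chromane
Product: 18 (2R,3S,4R)‑8‑allyl‑2‑[2,5‑bis(methoxymethoxy)phenyl]‑4,6‑dimethoxy‑5,7‑bis(methoxymethoxy)chroman‑3‑ol, via fluorosilane 17 (not isolated)
Conditions: TBAF, THF, 0 °C; then KHCO3, 30% H2O2, MeOH/THF, 40 °C
Reagents that add atoms: tetrabutylammonium fluoride, CCCC[N+](CCCC)(CCCC)CCCC.[F-] (fluorine of 17); hydrogen peroxide, OO (oxygen of 18)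
Why: Tamao–Fleming oxidation in its benzyldimethylsilyl form; fluoride cleaves the benzyl group to a fluorosilane and buffered peroxide inserts oxygen into C3–Si with retention, so C3–OH stays trans to the C2 aryl group, and no acid is present to trigger Peterson‑type loss of the C4 methoxy group.

**Step 11**
Reactants: 18 (2R,3S,4R)‑8‑allyl‑2‑[2,5‑bis(methoxymethoxy)phenyl]‑4,6‑dimethoxy‑5,7‑bis(methoxymethoxy)chroman‑3‑ol
Product: 19 (2R,3S,4R)‑8‑allyl‑2‑[2,5‑bis(methoxymethoxy)phenyl]‑3‑[(tert‑butyldimethylsilyl)oxy]‑4,6‑dimethoxy‑5,7‑bis(methoxymethoxy)chromane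
Conditions: TBSCl, imidazole, DMAP (cat.), DMF, 40 °C
Reagents that add atoms: tert‑butyldimethylsilyl chloride, CC(C)(C)[Si](C)(C)Cl
Why: silylation of the secondary alcohol under basic conditions blocks C3–OH so that only C4 is oxidised later, and leaves the acid‑labile C4 ether untouched.

**Step 12**
Reactants: 19 (2R,3S,4R)‑8‑allyl‑2‑[2,5‑bis(methoxymethoxy)phenyl]‑3‑[(tert‑butyldimethylsilyl)oxy]‑4,6‑dimethoxy‑5,7‑bis(methoxymethoxy)chromane
Product: 20 (2R,3S)‑8‑allyl‑2‑[2,5‑bis(methoxymethoxy)phenyl]‑3‑[(tert‑butyldimethylsilyl)oxy]‑6‑methoxy‑5,7‑bis(methoxymethoxy)chroman‑4‑ol (mixture of C4 epimers)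
Conditions: PPTS (cat.), acetone/H2O (4:1), rt
Reagents that add atoms: water, O
Why: SN1 solvolysis of the benzylic methyl ether through the cation stabilised by the three ortho/para oxygens of the A ring should proceed under acid too weak to cleave aryl MOM or TBS ethers; the C4 configuration does not matter.

**Step 13**
Reactants: 20 (2R,3S)‑8‑allyl‑2‑[2,5‑bis(methoxymethoxy)phenyl]‑3‑[(tert‑butyldimethylsilyl)oxy]‑6‑methoxy‑5,7‑bis(methoxymethoxy)chroman‑4‑ol
Product: 21 (2R,3R)‑8‑allyl‑2‑[2,5‑bis(methoxymethoxy)phenyl]‑3‑[(tert‑butyldimethylsilyl)oxy]‑6‑methoxy‑5,7‑bis(methoxymethoxy)chroman‑4‑one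
Conditions: DMP, NaHCO3, CH2Cl2, 0 °C → rt
Reagents that add atoms: none
Why: Dess–Martin oxidation converts both C4 epimers of the benzylic alcohol into the aryl ketone under buffered, non‑basic conditions, so the α‑centre C3 is not enolised and the allyl group is untouched.

**Step 14**
Reactants: 21 (2R,3R)‑8‑allyl‑2‑[2,5‑bis(methoxymethoxy)phenyl]‑3‑[(tert‑butyldimethylsilyl)oxy]‑6‑methoxy‑5,7‑bis(methoxymethoxy)chroman‑4‑one
Product: 22 (2R,3R)‑2‑[2,5‑bis(methoxymethoxy)phenyl]‑3‑[(tert‑butyldimethylsilyl)oxy]‑6‑methoxy‑5,7‑bis(methoxymethoxy)‑8‑(3‑methylbut‑2‑en‑1‑yl)chroman‑4‑one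
Conditions: Grubbs II (5 mol %), 2‑methyl‑2‑butene (excess), CH2Cl2, 40 °C
Reagents that add atoms: 2‑methyl‑2‑butene, CC=C(C)C
Why: olefin cross‑metathesis of the terminal allyl group with excess 2‑methyl‑2‑butene exchanges =CH2 for =CMe2 under neutral conditions that preserve the α‑silyloxy ketone.

**Step 15**
Reactants: 22 (2R,3R)‑2‑[2,5‑bis(methoxymethoxy)phenyl]‑3‑[(tert‑butyldimethylsilyl)oxy]‑6‑methoxy‑5,7‑bis(methoxymethoxy)‑8‑(3‑methylbut‑2‑en‑1‑yl)chroman‑4‑one
Product: 23 (2R,3R)‑2‑(2,5‑dihydroxyphenyl)‑3,5,7‑trihydroxy‑6‑methoxy‑8‑(3‑methylbut‑2‑en‑1‑yl)chroman‑4‑one (CNP0287732.1)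
Conditions: 3 M aq. HCl, MeOH, 45 °C
Reagents that add atoms: none
Why: acid‑catalysed acetal exchange removes the four aryl MOM ethers and the same medium cleaves the TBS ether; the 2,3‑trans dihydroflavonol is the thermodynamically preferred arrangement and should not epimerise under acid.

**Compound list**
1 | 2‑methoxyresorcinol (2‑methoxybenzene‑1,3‑diol) | COc1c(O)cccc1O | starting material
2 | 2‑methoxy‑1,3‑bis(methoxymethoxy)benzene | COCOc1cccc(OCOC)c1OC | intermediate
3 | 2‑[4‑methoxy‑3,5‑bis(methoxymethoxy)phenyl]‑4,4,5,5‑tetramethyl‑1,3,2‑dioxaborolane | COCOc1cc(B2OC(C)(C)C(C)(C)O2)cc(OCOC)c1OC | intermediate (not isolated)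
4 | 4‑methoxy‑3,5‑bis(methoxymethoxy)phenol | COCOc1cc(O)cc(OCOC)c1OC | intermediate
5 | allyl bromide | C=CCBr | starting material
6 | 5‑(allyloxy)‑2‑methoxy‑1,3‑bis(methoxymethoxy)benzene | C=CCOc1cc(OCOC)c(OC)c(OCOC)c1 | intermediate
7 | 2‑allyl‑4‑methoxy‑3,5‑bis(methoxymethoxy)phenol | C=CCc1c(O)cc(OCOC)c(OC)c1OCOC | intermediate
8 | 3‑allyl‑2‑hydroxy‑5‑methoxy‑4,6‑bis(methoxymethoxy)benzaldehyde | O=Cc1c(O)c(CC=C)c(OCOC)c(OC)c1OCOC | intermediate
9 | 2,5‑dihydroxybenzaldehyde | O=Cc1cc(O)ccc1O | starting material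
10 | 2,5‑bis(methoxymethoxy)benzaldehyde | O=Cc1cc(OCOC)ccc1OCOC | intermediate
11 | 2‑ethynyl‑1,4‑bis(methoxymethoxy)benzene | C#Cc1cc(OCOC)ccc1OCOC | intermediate
12 | benzyldimethylsilane | C[SiH](C)Cc1ccccc1 | starting material
13 | (E)‑benzyl{2‑[2,5‑bis(methoxymethoxy)phenyl]ethenyl}dimethylsilane | C[Si](C)(Cc1ccccc1)/C=C/c1cc(OCOC)ccc1OCOC | intermediate
14 | 2‑allyl‑6‑(dimethoxymethyl)‑4‑methoxy‑3,5‑bis(methoxymethoxy)phenol (dimethyl acetal of 8) | COC(OC)c1c(O)c(CC=C)c(OCOC)c(OC)c1OCOC | intermediate (not isolated)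
15 | O‑methyl oxocarbenium ion of 8 (protonated 4‑methoxy o‑quinone methide; chiral phosphate counter‑ion) | C[O+]=Cc1c(O)c(CC=C)c(OCOC)c(OC)c1OCOC | intermediate (not isolated)
16 | (2R,3S,4R)‑8‑allyl‑3‑(benzyldimethylsilyl)‑2‑[2,5‑bis(methoxymethoxy)phenyl]‑4,6‑dimethoxy‑5,7‑bis(methoxymethoxy)chromane | COc1c(OCOC)c(CC=C)c2c(c1OCOC)[C@@H](OC)[C@H]([Si](C)(C)Cc1ccccc1)[C@@H](c1cc(OCOC)ccc1OCOC)O2 | intermediate
17 | (2R,3S,4R)‑8‑allyl‑2‑[2,5‑bis(methoxymethoxy)phenyl]‑3‑(fluorodimethylsilyl)‑4,6‑dimethoxy‑5,7‑bis(methoxymethoxy)chromane | COc1c(OCOC)c(CC=C)c2c(c1OCOC)[C@@H](OC)[C@H]([Si](C)(C)F)[C@@H](c1cc(OCOC)ccc1OCOC)O2 | intermediate (not isolated)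
18 | (2R,3S,4R)‑8‑allyl‑2‑[2,5‑bis(methoxymethoxy)phenyl]‑4,6‑dimethoxy‑5,7‑bis(methoxymethoxy)chroman‑3‑ol | COc1c(OCOC)c(CC=C)c2c(c1OCOC)[C@@H](OC)[C@H](O)[C@@H](c1cc(OCOC)ccc1OCOC)O2 | intermediate
19 | (2R,3S,4R)‑8‑allyl‑2‑[2,5‑bis(methoxymethoxy)phenyl]‑3‑[(tert‑butyldimethylsilyl)oxy]‑4,6‑dimethoxy‑5,7‑bis(methoxymethoxy)chromane | COc1c(OCOC)c(CC=C)c2c(c1OCOC)[C@@H](OC)[C@H](O[Si](C)(C)C(C)(C)C)[C@@H](c1cc(OCOC)ccc1OCOC)O2 | intermediate
20 | (2R,3S)‑8‑allyl‑2‑[2,5‑bis(methoxymethoxy)phenyl]‑3‑[(tert‑butyldimethylsilyl)oxy]‑6‑methoxy‑5,7‑bis(methoxymethoxy)chroman‑4‑ol (C4 epimers) | COc1c(OCOC)c(CC=C)c2c(c1OCOC)C(O)[C@H](O[Si](C)(C)C(C)(C)C)[C@@H](c1cc(OCOC)ccc1OCOC)O2 | intermediate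
21 | (2R,3R)‑8‑allyl‑2‑[2,5‑bis(methoxymethoxy)phenyl]‑3‑[(tert‑butyldimethylsilyl)oxy]‑6‑methoxy‑5,7‑bis(methoxymethoxy)chroman‑4‑one | COc1c(OCOC)c(CC=C)c2c(c1OCOC)C(=O)[C@H](O[Si](C)(C)C(C)(C)C)[C@@H](c1cc(OCOC)ccc1OCOC)O2 | intermediate
22 | (2R,3R)‑2‑[2,5‑bis(methoxymethoxy)phenyl]‑3‑[(tert‑butyldimethylsilyl)oxy]‑6‑methoxy‑5,7‑bis(methoxymethoxy)‑8‑(3‑methylbut‑2‑en‑1‑yl)chroman‑4‑one | COc1c(OCOC)c(CC=C(C)C)c2c(c1OCOC)C(=O)[C@H](O[Si](C)(C)C(C)(C)C)[C@@H](c1cc(OCOC)ccc1OCOC)O2 | intermediate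
23 | (2R,3R)‑2‑(2,5‑dihydroxyphenyl)‑3,5,7‑trihydroxy‑6‑methoxy‑8‑(3‑methylbut‑2‑en‑1‑yl)chroman‑4‑one | COc1c(O)c(CC=C(C)C)c2c(c1O)C(=O)[C@H](O)[C@@H](c1cc(O)ccc1O)O2 | target

**Count**
Total steps: 15. Longest linear sequence: 12 (steps 1–5, then 9–15); the B‑ring branch (steps 6–8) joins at step 9.

**Steps most likely to fail**

1. Step 9. The β‑silyl cation may lose silicon before the phenol closes the ring, or the adduct may lose methoxysilane under the acid. Face or endo/exo control may also be too low, which would erode the enantiomeric purity once C4 is oxidised.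
 Fallback (known chalcone‑epoxide chemistry), setting out from 8 and 10 and coming back at 23: MOM protection of the phenol of 8 gives 3‑allyl‑5‑methoxy‑2,4,6‑tris(methoxymethoxy)benzaldehyde F1. Methylmagnesium bromide gives the carbinol F2 and Dess–Martin oxidation the acetophenone F3. Claisen–Schmidt condensation with 10 (KOH, EtOH) gives the (E)‑chalcone F4, and cross‑metathesis with 2‑methyl‑2‑butene the prenyl chalcone F5. Juliá–Colonna epoxidation (poly‑L‑leucine, urea–H2O2, DBU) should give the (2R,3S)‑epoxy ketone F6. HCl in methanol then removes the MOM groups, and the freed 2'‑hydroxyl opens the epoxide at the benzylic carbon with inversion to give the trans‑dihydroflavonol 23.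

2. Step 10. Fluoride at silicon may trigger anti‑elimination across C3–Si/C2–O1 (ring opening) or across C3–Si/C4–OMe instead of oxidation.
 Fallback, setting out from 16 and coming back at 18: the elimination is used on purpose. Catalytic camphorsulfonic acid in CH2Cl2 effects Peterson‑type loss of the silyl and methoxy groups to the (S)‑flav‑3‑ene F7. Dimethyldioxirane in acetone/methanol at low temperature should epoxidise the electron‑rich C3=C4 bond on the face opposite the 2‑aryl group to the epoxide F8. Methanol then opens F8 at the benzylic C4 with inversion, in the same flask, to give 18; any C4 epimer formed converges at 21.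

3. Step 15. The hindered C3 silyl ether may cleave slowly and force acid conditions under which the prenyl group cyclises onto the 7‑hydroxyl or adds methanol.
 Fallback, setting out from 21 and coming back at 23: the order of the last two operations is reversed. HCl in methanol on the allyl ketone 21, which has no acid‑sensitive trisubstituted alkene, gives the free 8‑allyl dihydroflavonol F9. Cross‑metathesis of F9 with 2‑methyl‑2‑butene (Grubbs II), which tolerates free phenols, then gives 23.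

**Further compounds**
F1 | step 9 | 3‑allyl‑5‑methoxy‑2,4,6‑tris(methoxymethoxy)benzaldehyde | O=Cc1c(OCOC)c(CC=C)c(OCOC)c(OC)c1OCOC
F2 | step 9 | 1‑[3‑allyl‑5‑methoxy‑2,4,6‑tris(methoxymethoxy)phenyl]ethan‑1‑ol | CC(O)c1c(OCOC)c(CC=C)c(OCOC)c(OC)c1OCOC
F3 | step 9 | 1‑[3‑allyl‑5‑methoxy‑2,4,6‑tris(methoxymethoxy)phenyl]ethan‑1‑one | CC(=O)c1c(OCOC)c(CC=C)c(OCOC)c(OC)c1OCOC
F4 | step 9 | (E)‑1‑[3‑allyl‑5‑methoxy‑2,4,6‑tris(methoxymethoxy)phenyl]‑3‑[2,5‑bis(methoxymethoxy)phenyl]prop‑2‑en‑1‑one | O=C(/C=C/c1cc(OCOC)ccc1OCOC)c1c(OCOC)c(CC=C)c(OCOC)c(OC)c1OCOC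
F5 | step 9 | (E)‑3‑[2,5‑bis(methoxymethoxy)phenyl]‑1‑[5‑methoxy‑2,4,6‑tris(methoxymethoxy)‑3‑(3‑methylbut‑2‑en‑1‑yl)phenyl]prop‑2‑en‑1‑one | O=C(/C=C/c1cc(OCOC)ccc1OCOC)c1c(OCOC)c(CC=C(C)C)c(OCOC)c(OC)c1OCOC
F6 | step 9 | {(2R,3S)‑3‑[2,5‑bis(methoxymethoxy)phenyl]oxiran‑2‑yl}[5‑methoxy‑2,4,6‑tris(methoxymethoxy)‑3‑(3‑methylbut‑2‑en‑1‑yl)phenyl]methanone | O=C([C@@H]1O[C@H]1c1cc(OCOC)ccc1OCOC)c1c(OCOC)c(CC=C(C)C)c(OCOC)c(OC)c1OCOC
F7 | step 10 | (S)‑8‑allyl‑2‑[2,5‑bis(methoxymethoxy)phenyl]‑6‑methoxy‑5,7‑bis(methoxymethoxy)‑2H‑chromene | COc1c(OCOC)c(CC=C)c2c(c1OCOC)C=C[C@@H](c1cc(OCOC)ccc1OCOC)O2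
F8 | step 10 | 3,4‑epoxide of F7, oxirane on the face opposite the 2‑aryl group | COc1c(OCOC)c(CC=C)c2c(c1OCOC)[C@@H]1O[C@@H]1[C@@H](c1cc(OCOC)ccc1OCOC)O2
F9 | step 15 | (2R,3R)‑8‑allyl‑2‑(2,5‑dihydroxyphenyl)‑3,5,7‑trihydroxy‑6‑methoxychroman‑4‑one | COc1c(O)c(CC=C)c2c(c1O)C(=O)[C@H](O)[C@@H](c1cc(O)ccc1O)O2
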